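**Remark.** The SMILES is read as epicatechin-(4β→6)-epicatechin-(4β→6)-epicatechin: every unit is 2R,3R (2,3-cis), and both interflavan bonds are 4S, on the face of ring C opposite to the C2 aryl and C3 hydroxyl groups (β). The three C3 hydroxyls are carried free throughout. "Top", "middle" and "bottom" unit follow the SMILES from left to right.

## The problem

The target consists of three (2R,3R)-flavan-3-ol units joined only by two C(sp3)–C(sp2) bonds, each from C4 of a ring C to C6 of ring A of the next unit. The units are available with all six C2/C3 stereocentres in place, so the synthesis has to solve the joining, not the rings. The first difficulty is position: in ring A both C6 and C8 are aromatic CH groups with two ortho oxygens and one para oxygen, electrophiles innately prefer C8, and the target needs C6 twice. The second is chain length: the middle unit must be a nucleophile at C6 and an electrophile at C4, and a unit that is both at once oligomerises. The third is configuration at the two new C4 stereocentres, which must be trans to the neighbouring C3–OH; the axial C3–OH of the 2,3-cis series can control this, while C2 is at risk only under base as long as the 4'-phenol is free. The product is a dodecaphenol with three air-sensitive catechols, and its interflavan bonds are reversible Friedel–Crafts bonds that acid cleaves, so the end game must be neutral and reductive. The feature that makes the key step possible is this: C4 of ring C is benzylic to ring A and conjugated through C4a with O5 (ortho) and O7 (para), so a C4–O bond ionises under a hard Lewis acid and a C4–S bond under a thiophile, and once C8 carries bromine, C6 is the only unsubstituted carbon of ring A. The middle unit can therefore keep a silent C4–S bond while its C6 reacts and be switched to electrophile afterwards in the same flask.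

## Retrosynthesis

**9 ⇒ 8.** Twelve O–benzyl bonds and four aryl C–Br bonds are cut. Ether protection is needed because benzylic C4 oxidation and Lewis-acid coupling both demand alkylated phenols. Benzyl and bromine are chosen because both fall in one neutral hydrogenolysis, whereas silyl or methyl ethers would need fluoride or strong Lewis acid on a polyphenol. The forward step must reduce sixteen bonds without letting acid build up.

**8 ⇒ 6 + 5 + 3 (through 7).** Both interflavan bonds are cut in one operation. Cutting only one bond would leave a dimer that has to be isolated and, in the bottom-up order, a middle unit that is nucleophile and electrophile at the same time. The top-down order removes this: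
- In the first stage the only cation precursor under a hard Lewis acid is 6, which has no free ring-A carbon, and the only free aromatic carbon is C6 of 5.
- In the second stage the only cation precursor under a thiophile is 7, and the only free aromatic carbon is C6 of 3.

Three monomers of at most four steps each give a product with three units and eight stereocentres. The forward reaction must deliver β attack twice and leave the sulfide untouched in the first stage.

**6 ⇒ 4 and 5 ⇒ 4.** One C6–Br bond (for 6) or the C4–S bond in exchange for C4–O (for 5) is cut. Both outer functions of the key step thus come from one common intermediate, which already has the C8 cap and the C4β oxygen. The alternative of making the sulfide and the dibromide on separate lines from 2 would double the oxidation step.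

**4 ⇒ 3.** The C4–O bond is cut back to the CH2 group. Compound 3 is also the bottom unit, so one compound serves three purposes. The forward step is a benzylic oxidation that must choose C4 and the β face.

**3 ⇒ 2 ⇒ 1.** The C8–Br bond and four O–benzyl bonds are cut. The innate C8 preference that would misdirect the interflavan bond is used to place the cap. Compound 1 supplies all C2 and C3 stereocentres.

## Roads not taken

**Alternative 1:** One interflavan bond at a time, from the bottom (the most obvious route). The middle–bottom bond is made first by Lewis-acid coupling of 4 with 3 to the capped dimer A1; then 6 is coupled to the free C6 of A1 to give 8. In the first coupling 4 has both a free C6 and an ionisable C4, so self-condensation competes statistically; it can only be held down by an excess of 3 and by separating higher oligomers. Two acid-labile intermediates are isolated. The step count equals that of the chosen plan, but the chosen plan has exactly one electrophilic and one nucleophilic site in every stage, so stoichiometry is 1:1:1 and chain length is fixed by design.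

**Alternative 2:** The same bonds closed intramolecularly. O5 of a lower unit, which is ortho only to C6, would be tied by a diacid linker to O3 of a C4-activated upper unit, and the interflavan bond closed as a large ring by Friedel–Crafts reaction; the linker would then be removed. This needs the 5-hydroxy lower unit A2, that is, a differentiation of O5 from O7 that 1 does not offer, on two units. The anchor O3 lies on the α face while the bond must form on the β face, so only long linkers can give 3,4-trans. Linker installation and removal twice more than doubles the step count, and a cap at C8 achieves the same regiocontrol in one step.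

**Alternative 3:** Interflavan bond first, ring C afterwards. O1–C2 and C4–C4a of the lower units are cut, leaving phloroglucinol. The cation from 4 would add to phloroglucinol to give A3, in which the hydroxyl para to the new bond is unique. Its alkylation by a chiral three-carbon aryl epoxide and a 6-endo epoxide–arene closure onto either of the two equivalent ortho carbons would give a 6-linked flavan by symmetry, without a cap. The regiochemical logic is attractive, but the C2/C3 stereocentres of two units would have to be built instead of taken from 1, the three phenols of A3 would have to be told apart, and the new middle unit would still need C4 oxidation. The linear sequence would be well over twice as long.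

Key step: step 6

## Steps

Step 1
Reactants: 1 (−)-epicatechin
Product: 2 5,7,3',4'-tetra-O-benzyl-(−)-epicatechin
Conditions: BnBr (4.4 equiv), K2CO3, DMF, 0 °C to rt
Reagents that add atoms: benzyl bromide, BrCc1ccccc1
Why: Williamson etherification; K2CO3 deprotonates only the four phenols, the secondary C3–OH stays free, and the cold start limits C-benzylation of ring A and base-induced C2 epimerisation through the ring-B quinone methide; no stereocentre is touched.

Step 2
Reactants: 2 5,7,3',4'-tetra-O-benzyl-(−)-epicatechin
Product: 3 8-bromo-5,7,3',4'-tetra-O-benzylepicatechin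
Conditions: NBS (1.0 equiv), CH2Cl2, −78 to 0 °C
Reagents that add atoms: N-bromosuccinimide, O=C1CCC(=O)N1Br
Why: Electrophilic aromatic bromination; in the tetra-O-benzyl ether C8 (ortho to O1 and O7, para to O5) is the most reactive ring-A carbon, C6 being shielded by two benzyloxy groups and ring B being less activated, so one equivalent of NBS caps exactly the position that would otherwise take the interflavan bond.

Step 3
Reactants: 3 8-bromo-5,7,3',4'-tetra-O-benzylepicatechin
Product: 4 8-bromo-4β-(2-ethoxyethoxy)-5,7,3',4'-tetra-O-benzylepicatechin (2,3-cis, 3,4-trans)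
Conditions: DDQ (2 equiv), 2-ethoxyethanol (5 equiv), CH2Cl2, rt
Reagents that add atoms: 2-ethoxyethanol, CCOCCO
Why: Benzylic C–H oxidation by DDQ; C4, benzylic to the trioxygenated ring A, is the established site of hydride abstraction in benzylated flavan-3-ols, and the alcohol captures the cation anti to the axial C3–OH, which sets the 4β ether.

Step 4
Reactants: 4 8-bromo-4β-(2-ethoxyethoxy)-5,7,3',4'-tetra-O-benzylepicatechin
Product: 5 8-bromo-4β-(2,6-dimethylphenylthio)-5,7,3',4'-tetra-O-benzylepicatechin (2,3-cis, 3,4-trans)
Conditions: 2,6-dimethylbenzenethiol (2 equiv), BF3·OEt2 (0.5 equiv), CH2Cl2, −78 to −40 °C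
Reagents that add atoms: 2,6-dimethylbenzenethiol, Cc1cccc(C)c1S
Why: Lewis-acid SN1 exchange of the thiolysis type; BF3 ionises the C4–O bond and the soft thiol in excess captures the cation faster than C6 of another molecule, again anti to C3–OH (4β); the hindered aryl sulfide is inert to hard Lewis acids, which makes C4 of this unit latent.

Step 5
Reactants: 4 8-bromo-4β-(2-ethoxyethoxy)-5,7,3',4'-tetra-O-benzylepicatechin
Product: 6 6,8-dibromo-4β-(2-ethoxyethoxy)-5,7,3',4'-tetra-O-benzylepicatechin (2,3-cis, 3,4-trans)
Conditions: NBS (1.1 equiv), CH2Cl2, 0 °C to rt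
Reagents that add atoms: N-bromosuccinimide, O=C1CCC(=O)N1Br
Why: Second electrophilic bromination at C6, the last free ring-A carbon, still activated by O5 and O7 (ortho) and O1 (para) and more reactive than ring B; it removes the only nucleophilic carbon of the future top unit, the C4 ether is inert to NBS and no stereocentre changes.

Step 6
Reactants: 6 6,8-dibromo-4β-(2-ethoxyethoxy)-5,7,3',4'-tetra-O-benzylepicatechin; 5 8-bromo-4β-(2,6-dimethylphenylthio)-5,7,3',4'-tetra-O-benzylepicatechin; 3 8-bromo-5,7,3',4'-tetra-O-benzylepicatechin
Product: 8 protected trimer [6,8-dibromo-tetra-O-benzylepicatechin]-(4β→6)-[8-bromo-tetra-O-benzylepicatechin]-(4β→6)-[8-bromo-tetra-O-benzylepicatechin], via dimeric sulfide 7 (not isolated)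
Conditions: one flask; 6 (1.0 equiv), 5 (1.0 equiv), BF3·OEt2 (1 equiv), 4 Å molecular sieves, CH2Cl2, −78 to −30 °C; then 3 (1.2 equiv), AgBF4 (1.5 equiv), THF/CH2Cl2, −40 to 0 °C
Reagents that add atoms: none
Why: BF3, chelated by the two ether oxygens at C4 of 6, ionises the C4–O bond to a benzylic cation stabilised through C4a by O5 and O7; the sulfide of 5 is not touched by this hard acid and 6 has no free ring-A carbon, so the only nucleophile is C6 of 5 and Friedel–Crafts substitution gives 7. AgBF4 then binds the sulfur of 7 and generates the second cation, at C4 of the middle unit, which is captured by C6 of 3, the only unsubstituted ring-A carbon left in the flask. The closest known reaction type is the Lewis-acid-promoted SN1 Friedel–Crafts formation of interflavan bonds from 4-alkoxy and 4-thio flavan-3-ols, with hard/soft orthogonal activation of the two leaving groups. No ring is closed. The two new stereocentres, C4 of the top unit and C4 of the middle unit, are set by the neighbouring axial C3–OH of the 2,3-cis half-chair: the arene adds pseudo-axially on the β face, anti to C3–O and away from the C2 aryl group, giving 3,4-trans both times. Regioselectivity for C6 is secured by the bromine at C8 of 5 and of 3. Chain length is secured because each stage holds exactly one cation precursor and one free aromatic carbon. Chemoselectivity rests on the inertness of the hindered aryl sulfide towards BF3 and towards the top-unit cation in the first stage.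

Step 7
Reactants: 8 protected trimer
Product: 9 epicatechin-(4β→6)-epicatechin-(4β→6)-epicatechin (CNP0163146.2)
Conditions: H2 (1 atm), Pd(OH)2 on carbon, Et3N (4.4 equiv), THF/MeOH/H2O, rt; filtration under argon, Sephadex LH-20, freeze-drying
Reagents that add atoms: none
Why: Catalytic hydrogenolysis cleaves the twelve O–benzyl bonds and the four aryl C–Br bonds in one neutral operation; Et3N takes up the HBr so that the acid-labile interflavan bonds are not cleaved, and the benzylic C2–O1 and C4–aryl bonds are not hydrogenolysed under these mild conditions, so all eight stereocentres are kept.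

## Compound list

1 | (−)-epicatechin, (2R,3R)-2-(3,4-dihydroxyphenyl)chromane-3,5,7-triol | Oc1cc(O)c2c(c1)O[C@H](c1ccc(O)c(O)c1)[C@H](O)C2 | starting material

2 | 5,7,3',4'-tetra-O-benzyl-(−)-epicatechin | C(c1ccccc1)Oc1cc(OCc3ccccc3)c2c(c1)O[C@H](c1ccc(OCc3ccccc3)c(OCc3ccccc3)c1)[C@H](O)C2 | intermediate

3 | 8-bromo-5,7,3',4'-tetra-O-benzylepicatechin (bottom unit) | C(c1ccccc1)Oc1cc(OCc3ccccc3)c2c(c1Br)O[C@H](c1ccc(OCc3ccccc3)c(OCc3ccccc3)c1)[C@H](O)C2 | intermediate

4 | 8-bromo-4β-(2-ethoxyethoxy)-5,7,3',4'-tetra-O-benzylepicatechin | C(c1ccccc1)Oc1cc(OCc3ccccc3)c2c(c1Br)O[C@H](c1ccc(OCc3ccccc3)c(OCc3ccccc3)c1)[C@H](O)[C@H]2OCCOCC | intermediate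

5 | 8-bromo-4β-(2,6-dimethylphenylthio)-5,7,3',4'-tetra-O-benzylepicatechin (middle unit) | C(c1ccccc1)Oc1cc(OCc3ccccc3)c2c(c1Br)O[C@H](c1ccc(OCc3ccccc3)c(OCc3ccccc3)c1)[C@H](O)[C@H]2Sc1c(C)cccc1C | intermediate

6 | 6,8-dibromo-4β-(2-ethoxyethoxy)-5,7,3',4'-tetra-O-benzylepicatechin (top unit) | C(c1ccccc1)Oc1c(Br)c(OCc3ccccc3)c2c(c1Br)O[C@H](c1ccc(OCc3ccccc3)c(OCc3ccccc3)c1)[C@H](O)[C@H]2OCCOCC | intermediate

7 | dimeric sulfide [6,8-dibromo-tetra-O-benzylepicatechin]-(4β→6)-[8-bromo-4β-(2,6-dimethylphenylthio)-tetra-O-benzylepicatechin] | C(c1ccccc1)Oc1c(Br)c(OCc3ccccc3)c2c(c1Br)O[C@H](c1ccc(OCc3ccccc3)c(OCc3ccccc3)c1)[C@H](O)[C@H]2c1c(OCc3ccccc3)c(Br)c2c(c1OCc3ccccc3)[C@H](Sc1c(C)cccc1C)[C@@H](O)[C@@H](c1ccc(OCc3ccccc3)c(OCc3ccccc3)c1)O2 | intermediate (not isolated)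

8 | protected trimer [6,8-dibromo-tetra-O-benzylepicatechin]-(4β→6)-[8-bromo-tetra-O-benzylepicatechin]-(4β→6)-[8-bromo-tetra-O-benzylepicatechin] | C(c1ccccc1)Oc1c(Br)c(OCc3ccccc3)c2c(c1Br)O[C@H](c1ccc(OCc3ccccc3)c(OCc3ccccc3)c1)[C@H](O)[C@H]2c1c(OCc3ccccc3)c(Br)c2c(c1OCc3ccccc3)[C@H](c1c(OCc4ccccc4)c(Br)c3c(c1OCc4ccccc4)C[C@@H](O)[C@@H](c1ccc(OCc4ccccc4)c(OCc4ccccc4)c1)O3)[C@@H](O)[C@@H](c1ccc(OCc3ccccc3)c(OCc3ccccc3)c1)O2 | intermediate

9 | epicatechin-(4β→6)-epicatechin-(4β→6)-epicatechin (CNP0163146.2) | Oc1cc(O)c2c(c1)O[C@H](c1ccc(O)c(O)c1)[C@H](O)[C@H]2c1c(O)cc2c(c1O)[C@H](c1c(O)cc3c(c1O)C[C@@H](O)[C@@H](c1ccc(O)c(O)c1)O3)[C@@H](O)[C@@H](c1ccc(O)c(O)c1)O2 | target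

## Step count and least certain steps

Total step count: 7. Longest linear sequence: 6 steps (1 → 2 → 3 → 4 → 5 or 6 → 8 → 9).

**Step 6 (key step).**
- What may go wrong: slow ionisation of 6, because its two bromine atoms force both ring-A benzyloxy donors out of conjugation. The temperature would then have to be raised until the sulfide of 5 or 7 starts to ionise too, and the one-electrophile/one-nucleophile order would be lost (scrambled oligomers). In the second stage, slow capture at the shielded C6 of 3 may let the middle-unit cation drift to O-alkylation at a C3–OH or to elimination towards the flav-3-ene, and silver may bind the hindered aryl sulfide too weakly.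
- Fallback (no sulfur; the CH2 at the chain end is the latent electrophile and every bond is made in a separate, isolated operation): it sets out from 6 and 3. TMSOTf-catalysed Friedel–Crafts coupling (CH2Cl2, −78 to −40 °C) should give the dimer [6,8-dibromo-tetra-O-benzylepicatechin]-(4β→6)-[8-bromo-tetra-O-benzylepicatechin] F1. Its only CH2 group (C4 of the lower unit) is oxidised with DDQ and 2-ethoxyethanol to the 4β-(2-ethoxyethoxy) dimer F2. A second TMSOTf coupling of F2 with 3 comes back to the route at 8.

**Step 5.**
- What may go wrong: bromination straying to ring B or stalling at the shielded C6, or ionisation of the C4 ether by traces of HBr.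
- Fallback (no C6 cap on the top unit; chain length held by stoichiometry): it sets out from 4 and 5. BF3·OEt2 coupling with 5 in threefold excess should give the tribromo dimeric sulfide [8-bromo-tetra-O-benzylepicatechin]-(4β→6)-[8-bromo-4β-(2,6-dimethylphenylthio)-tetra-O-benzylepicatechin] F3, which is separated from the excess of 5. AgBF4 coupling of F3 with an excess of 3 gives the tribromo protected trimer [8-bromo-tetra-O-benzylepicatechin]-(4β→6)-[8-bromo-tetra-O-benzylepicatechin]-(4β→6)-[8-bromo-tetra-O-benzylepicatechin] F4. Hydrogenolysis under the conditions of step 7 comes back to the route at 9.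

**Step 3.**
- What may go wrong: slower hydride abstraction from the brominated ring, with incomplete conversion or over-oxidation to the C4 ketone.
- Fallback (oxidise before capping): it sets out from 2. DDQ and 2-ethoxyethanol should give 4β-(2-ethoxyethoxy)-5,7,3',4'-tetra-O-benzylepicatechin F5, which NBS (1 equiv) brominates at C8 to come back to the route at 4.

**Step 7.**
- What may go wrong: incomplete hydrogenolysis of the four hindered C–Br bonds, retardation of O-debenzylation by the amine, acid-induced cleavage of interflavan bonds if HBr is not fully buffered, and air oxidation during isolation.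
- Fallback (bromine removed before the benzyl groups): it sets out from 8. Bromine–lithium exchange (n-BuLi in excess, THF, −78 °C, then MeOH) should give the bromine-free dodeca-O-benzyl trimer F6. Hydrogenolysis of F6 without base (H2, Pd(OH)2 on carbon, THF/MeOH/H2O) comes back to the route at 9.

## Further compounds

F1 | step 6 | [6,8-dibromo-tetra-O-benzylepicatechin]-(4β→6)-[8-bromo-tetra-O-benzylepicatechin] | C(c1ccccc1)Oc1c(Br)c(OCc3ccccc3)c2c(c1Br)O[C@H](c1ccc(OCc3ccccc3)c(OCc3ccccc3)c1)[C@H](O)[C@H]2c1c(OCc3ccccc3)c(Br)c2c(c1OCc3ccccc3)C[C@@H](O)[C@@H](c1ccc(OCc3ccccc3)c(OCc3ccccc3)c1)O2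
F2 | step 6 | [6,8-dibromo-tetra-O-benzylepicatechin]-(4β→6)-[8-bromo-4β-(2-ethoxyethoxy)-tetra-O-benzylepicatechin] | C(c1ccccc1)Oc1c(Br)c(OCc3ccccc3)c2c(c1Br)O[C@H](c1ccc(OCc3ccccc3)c(OCc3ccccc3)c1)[C@H](O)[C@H]2c1c(OCc3ccccc3)c(Br)c2c(c1OCc3ccccc3)[C@H](OCCOCC)[C@@H](O)[C@@H](c1ccc(OCc3ccccc3)c(OCc3ccccc3)c1)O2
F3 | step 5 | [8-bromo-tetra-O-benzylepicatechin]-(4β→6)-[8-bromo-4β-(2,6-dimethylphenylthio)-tetra-O-benzylepicatechin] | C(c1ccccc1)Oc1cc(OCc3ccccc3)c2c(c1Br)O[C@H](c1ccc(OCc3ccccc3)c(OCc3ccccc3)c1)[C@H](O)[C@H]2c1c(OCc3ccccc3)c(Br)c2c(c1OCc3ccccc3)[C@H](Sc1c(C)cccc1C)[C@@H](O)[C@@H](c1ccc(OCc3ccccc3)c(OCc3ccccc3)c1)O2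
F4 | step 5 | [8-bromo-tetra-O-benzylepicatechin]-(4β→6)-[8-bromo-tetra-O-benzylepicatechin]-(4β→6)-[8-bromo-tetra-O-benzylepicatechin] | C(c1ccccc1)Oc1cc(OCc3ccccc3)c2c(c1Br)O[C@H](c1ccc(OCc3ccccc3)c(OCc3ccccc3)c1)[C@H](O)[C@H]2c1c(OCc3ccccc3)c(Br)c2c(c1OCc3ccccc3)[C@H](c1c(OCc4ccccc4)c(Br)c3c(c1OCc4ccccc4)C[C@@H](O)[C@@H](c1ccc(OCc4ccccc4)c(OCc4ccccc4)c1)O3)[C@@H](O)[C@@H](c1ccc(OCc3ccccc3)c(OCc3ccccc3)c1)O2
F5 | step 3 | 4β-(2-ethoxyethoxy)-5,7,3',4'-tetra-O-benzylepicatechin | C(c1ccccc1)Oc1cc(OCc3ccccc3)c2c(c1)O[C@H](c1ccc(OCc3ccccc3)c(OCc3ccccc3)c1)[C@H](O)[C@H]2OCCOCC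
F6 | step 7 | dodeca-O-benzyl-epicatechin-(4β→6)-epicatechin-(4β→6)-epicatechin | C(c1ccccc1)Oc1cc(OCc3ccccc3)c2c(c1)O[C@H](c1ccc(OCc3ccccc3)c(OCc3ccccc3)c1)[C@H](O)[C@H]2c1c(OCc3ccccc3)cc2c(c1OCc3ccccc3)[C@H](c1c(OCc4ccccc4)cc3c(c1OCc4ccccc4)C[C@@H](O)[C@@H](c1ccc(OCc4ccccc4)c(OCc4ccccc4)c1)O3)[C@@H](O)[C@@H](c1ccc(OCc3ccccc3)c(OCc3ccccc3)c1)O2
A1 | alternative 1 | [8-bromo-tetra-O-benzylepicatechin]-(4β→6)-[8-bromo-tetra-O-benzylepicatechin] | C(c1ccccc1)Oc1cc(OCc3ccccc3)c2c(c1Br)O[C@H](c1ccc(OCc3ccccc3)c(OCc3ccccc3)c1)[C@H](O)[C@H]2c1c(OCc3ccccc3)c(Br)c2c(c1OCc3ccccc3)C[C@@H](O)[C@@H](c1ccc(OCc3ccccc3)c(OCc3ccccc3)c1)O2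
A2 | alternative 2 | 7,3',4'-tri-O-(tert-butyldimethylsilyl)epicatechin (5-OH free) | CC(C)(C)[Si](C)(C)Oc1cc(O)c2c(c1)O[C@H](c1ccc(O[Si](C)(C)C(C)(C)C)c(O[Si](C)(C)C(C)(C)C)c1)[C@H](O)C2
A3 | alternative 3 | 8-bromo-5,7,3',4'-tetra-O-benzylepicatechin-(4β→2)-phloroglucinol | C(c1ccccc1)Oc1cc(OCc3ccccc3)c2c(c1Br)O[C@H](c1ccc(OCc3ccccc3)c(OCc3ccccc3)c1)[C@H](O)[C@H]2c1c(O)cc(O)cc1O
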